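**Strategy.** The heptamer is cut at the O–C1 bond of the central ring D, whose C4–OH lies para to that ether oxygen. Ring D is therefore treated as a 2-aryloxy-syringic acid, and its carboxyl-bearing C1 is joined to the hindered ring-C phenol oxygen by an anodic, decarboxylative phenoxyl cross-coupling. This copies oxidative phlorotannin/syringate coupling, with CO2 as traceless leaving group. In one operation it should make the most congested diaryl ether, fix the 1,2-bis(aryloxy)-3,4,5-trioxy pattern of ring D, and unite a trimeric phenol with a tetrameric hydroxy acid. Both arms (rings A–B–C and E–F–G) come from one common trimer, grown by SNAr/Dakin cycles.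

Key step: step 13

Remark on stereochemistry: the target has no stereocentre and no hindered axis (freely rotating diaryl ethers); it is achiral, so no enantiocontrol is needed.
Remark on ring letters: A–G follow the order of the rings in the target SMILES. A is the terminal 2,4,6-trihydroxyphenyl ring and G the terminal 3,4,5-trihydroxyphenyl ring. In central ring D, C1 bears O–ring C, C2 is H, C3–C5 bear OH, and C6 bears O–ring E.
Assumption: 4-fluoro-2,6-dimethoxybenzaldehyde (5) is taken as a catalogue compound, like 1 and 14.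

Step 1
Reactants: 1 4-hydroxy-2,6-dimethoxybenzaldehyde
Product: 2 4-(benzyloxy)-2,6-dimethoxybenzaldehyde
Conditions: BnBr, K2CO3, DMF, 50 °C
Reagents that add atoms: benzyl bromide, BrCc1ccccc1
Why: Williamson ether synthesis on the only OH, which is acidified by the para formyl group and so alkylates cleanly under carbonate conditions.

Step 2
Reactants: 2 4-(benzyloxy)-2,6-dimethoxybenzaldehyde
Product: 4 4-(benzyloxy)-2,6-dimethoxyphenol, via aryl formate 3 (not isolated)
Conditions: mCPBA, CH2Cl2, 0 °C to rt; NaHCO3 wash; then K2CO3 (cat.), MeOH, rt, Ar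
Reagents that add atoms: mCPBA, OOC(=O)c1cccc(Cl)c1
Why: Dakin-type Baeyer–Villiger oxidation, in which the electron-rich 2,6-dimethoxyaryl group migrates in preference to H to give the formate, which mild methanolysis should convert to the phenol while the benzyl ether stays intact.

Step 3
Reactants: 4 4-(benzyloxy)-2,6-dimethoxyphenol; 5 4-fluoro-2,6-dimethoxybenzaldehyde
Product: 6 4-[4-(benzyloxy)-2,6-dimethoxyphenoxy]-2,6-dimethoxybenzaldehyde
Conditions: Cs2CO3, DMSO, 110 °C, Ar
Reagents that add atoms: none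
Why: SNAr, in which the para formyl group stabilises the Meisenheimer adduct and the small fluoride leaving group tolerates the di-ortho-substituted, electron-rich caesium phenoxide.

Step 4
Reactants: 6 4-[4-(benzyloxy)-2,6-dimethoxyphenoxy]-2,6-dimethoxybenzaldehyde
Product: 8 4-[4-(benzyloxy)-2,6-dimethoxyphenoxy]-2,6-dimethoxyphenol, via dimer formate 7 (not isolated)
Conditions: mCPBA, CH2Cl2, 0 °C to rt; NaHCO3 wash; then K2CO3 (cat.), MeOH, rt, Ar
Reagents that add atoms: mCPBA, OOC(=O)c1cccc(Cl)c1
Why: Dakin-type Baeyer–Villiger oxidation as in step 2, where the aldehyde flanked by two OMe groups should react faster than the ether-substituted rings and reveal the next hindered phenol.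

Step 5
Reactants: 8 4-[4-(benzyloxy)-2,6-dimethoxyphenoxy]-2,6-dimethoxyphenol; 5 4-fluoro-2,6-dimethoxybenzaldehyde
Product: 9 trimer aldehyde 4-{4-[4-(benzyloxy)-2,6-dimethoxyphenoxy]-2,6-dimethoxyphenoxy}-2,6-dimethoxybenzaldehyde
Conditions: Cs2CO3, DMSO, 110 °C, Ar
Reagents that add atoms: none
Why: SNAr as in step 3, since the nucleophilic site of 8 is the same 2,6-dimethoxyphenoxide and the remote aryloxy group does not change its reactivity.

Step 6
Reactants: 9 trimer aldehyde
Product: 11 common trimer phenol 4-{4-[4-(benzyloxy)-2,6-dimethoxyphenoxy]-2,6-dimethoxyphenoxy}-2,6-dimethoxyphenol, via trimer formate 10 (not isolated)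
Conditions: mCPBA, CH2Cl2, 0 °C to rt; NaHCO3 wash; then K2CO3 (cat.), MeOH, rt, Ar
Reagents that add atoms: mCPBA, OOC(=O)c1cccc(Cl)c1
Why: Dakin-type Baeyer–Villiger oxidation as in steps 2 and 4, giving the trimer that serves unchanged as the A–B–C arm and, after steps 7 and 8, as the E–F–G arm.

Step 7
Reactants: 11 common trimer phenol
Product: 12 5-{4-[4-(benzyloxy)-2,6-dimethoxyphenoxy]-2,6-dimethoxyphenoxy}-1,2,3-trimethoxybenzene
Conditions: MeI, K2CO3, acetone, reflux
Reagents that add atoms: iodomethane, CI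
Why: Williamson O-methylation of the single free phenol, which turns the flanked end of the trimer into the protected ring G.

Step 8
Reactants: 12 methylated benzyl trimer
Product: 13 3,5-dimethoxy-4-[2,6-dimethoxy-4-(3,4,5-trimethoxyphenoxy)phenoxy]phenol
Conditions: H2 (1 atm), Pd/C, EtOAc–MeOH, rt
Reagents that add atoms: none
Why: Catalytic hydrogenolysis should cleave only the benzyl ether, leaving methyl and diaryl ethers and unmasking the unhindered ring-E phenol.

Step 9
Reactants: 14 syringic acid (4-hydroxy-3,5-dimethoxybenzoic acid)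
Product: 15 benzyl 4-(benzyloxy)-3,5-dimethoxybenzoate
Conditions: BnBr (2.5 equiv), K2CO3, DMF, 60 °C
Reagents that add atoms: benzyl bromide, BrCc1ccccc1
Why: Double Williamson-type alkylation of phenoxide and carboxylate, so that both ring-D protecting groups can later be removed in one hydrogenolysis.

Step 10
Reactants: 15 benzyl 4-(benzyloxy)-3,5-dimethoxybenzoate
Product: 16 benzyl 4-(benzyloxy)-2-bromo-3,5-dimethoxybenzoate
Conditions: NBS (1.0 equiv), MeCN, 0 °C to rt, dark
Reagents that add atoms: N-bromosuccinimide, O=C1CCC(=O)N1Br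
Why: Electrophilic aromatic bromination at one of the two equivalent free positions (ortho and para to the OMe groups), while the benzyl groups are inert under ionic conditions.

Step 11
Reactants: 16 benzyl 4-(benzyloxy)-2-bromo-3,5-dimethoxybenzoate; 13 ring-E phenol of the E–F–G trimer
Product: 17 benzyl 4-(benzyloxy)-3,5-dimethoxy-2-(E–F–G-aryloxy)benzoate (full name in the list)
Conditions: CuI (10 mol %), picolinic acid (20 mol %), K3PO4, DMSO, 90 °C, Ar
Reagents that add atoms: none
Why: Ullmann-type Cu-catalysed diaryl ether coupling under conditions developed for hindered partners, with an unhindered electron-rich phenol and a bromide whose ortho ester assists oxidative addition at copper.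

Step 12
Reactants: 17 dibenzyl-protected ring-D ester carrying the E–F–G arm
Product: 18 4-hydroxy-3,5-dimethoxy-2-(E–F–G-aryloxy)benzoic acid (full name in the list)
Conditions: H2 (1 atm), Pd/C, THF–MeOH, rt
Reagents that add atoms: none
Why: Catalytic hydrogenolysis should remove the benzyl ester and the benzyl ether together, giving the 2-aryloxy-syringic acid needed for the key step.

Step 13
Reactants: 11 common trimer phenol (2.5 equiv, excess recovered); 18 2-aryloxy-syringic acid tetramer
Product: 20 protected heptamer with free ring-D C4–OH (full name in the list), via quinol ether acid 19 (not isolated)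
Conditions: undivided cell, RVC anode, Pt-wire cathode, controlled potential at the foot of the first phenolate wave (set by prior CV), nBu4NBF4, NaHCO3 buffer, MeCN–H2O 4:1, 0 °C, Ar; 18 added slowly over several hours; about 2 F per mol of 18
Reagents that add atoms: none
Why: Proposed new method: at the carbon anode, 11 and the ring-D phenol of 18 are each oxidised by one electron to aryloxyl radicals; the radical of 11, whose ortho and para carbons all carry oxygen, is persistent and should combine through oxygen with the spin-bearing, carboxyl-substituted C1 (para to O) of the transient radical of 18 to give quinol ether 19, a vinylogous β-keto acid that loses CO2 irreversibly and rearomatises to phenol 20. The closest known reaction type is the oxidative (laccase-, peroxidase- or Cu/O2-mediated) decarboxylative C–O polycondensation of syringic acid to poly(2,6-dimethoxy-1,4-phenylene oxide), together with anodic phenol C–O coupling; the new element is its use as a cross-coupling of two different, discrete phenols. No ring is closed and no stereocentre is formed. The step needs O-to-C1 regioselectivity and cross- over homo-selectivity: the first is secured because C3 and C5 of ring D carry OMe, so that only bond formation at C1 can end in rearomatisation by CO2 loss, while C–C coupling is blocked and other O–C adducts are reversible quinone-ketal-type dead ends; the second rests on the persistent-radical effect, with the more easily oxidised 11 kept in excess and 18 fed slowly, which also starves over-extension of 20 because that would need a further molecule of 18. The bond formed is the most congested diaryl ether of the target (three ortho substituents), and a radical O–C combination should be less sensitive to this hindrance than a metal-mediated reductive elimination.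

Step 14
Reactants: 20 protected heptamer (fifteen OMe, one OBn, one OH)
Product: 21 target CNP0304148.0
Conditions: BBr3 (excess), CH2Cl2, −78 °C to rt, Ar; then MeOH–H2O; degassed Sephadex LH-20 / RP-HPLC
Reagents that add atoms: none
Why: Lewis-acid ether cleavage, in which BBr3 complexes each alkyl aryl ether oxygen and bromide removes methyl or benzyl while the diaryl ether C–O bonds are inert, so hydrolysis of the aryl borates should release all seventeen hydroxyl groups.

**Compound list**

1 | 4-hydroxy-2,6-dimethoxybenzaldehyde | O=Cc1c(OC)cc(O)cc1OC | starting material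
2 | 4-(benzyloxy)-2,6-dimethoxybenzaldehyde | O=Cc1c(OC)cc(OCc2ccccc2)cc1OC | intermediate
3 | 4-(benzyloxy)-2,6-dimethoxyphenyl formate | O=COc1c(OC)cc(OCc2ccccc2)cc1OC | intermediate (not isolated)
4 | 4-(benzyloxy)-2,6-dimethoxyphenol | Oc1c(OC)cc(OCc2ccccc2)cc1OC | intermediate
5 | 4-fluoro-2,6-dimethoxybenzaldehyde | O=Cc1c(OC)cc(F)cc1OC | starting material
6 | 4-[4-(benzyloxy)-2,6-dimethoxyphenoxy]-2,6-dimethoxybenzaldehyde | O=Cc1c(OC)cc(Oc2c(OC)cc(OCc3ccccc3)cc2OC)cc1OC | intermediate
7 | 4-[4-(benzyloxy)-2,6-dimethoxyphenoxy]-2,6-dimethoxyphenyl formate | O=COc1c(OC)cc(Oc2c(OC)cc(OCc3ccccc3)cc2OC)cc1OC | intermediate (not isolated)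
8 | 4-[4-(benzyloxy)-2,6-dimethoxyphenoxy]-2,6-dimethoxyphenol | Oc1c(OC)cc(Oc2c(OC)cc(OCc3ccccc3)cc2OC)cc1OC | intermediate
9 | 4-{4-[4-(benzyloxy)-2,6-dimethoxyphenoxy]-2,6-dimethoxyphenoxy}-2,6-dimethoxybenzaldehyde | O=Cc1c(OC)cc(Oc2c(OC)cc(Oc3c(OC)cc(OCc4ccccc4)cc3OC)cc2OC)cc1OC | intermediate
10 | 4-{4-[4-(benzyloxy)-2,6-dimethoxyphenoxy]-2,6-dimethoxyphenoxy}-2,6-dimethoxyphenyl formate | O=COc1c(OC)cc(Oc2c(OC)cc(Oc3c(OC)cc(OCc4ccccc4)cc3OC)cc2OC)cc1OC | intermediate (not isolated)
11 | 4-{4-[4-(benzyloxy)-2,6-dimethoxyphenoxy]-2,6-dimethoxyphenoxy}-2,6-dimethoxyphenol (common trimer phenol) | Oc1c(OC)cc(Oc2c(OC)cc(Oc3c(OC)cc(OCc4ccccc4)cc3OC)cc2OC)cc1OC | intermediate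
12 | 5-{4-[4-(benzyloxy)-2,6-dimethoxyphenoxy]-2,6-dimethoxyphenoxy}-1,2,3-trimethoxybenzene | COc1c(OC)cc(Oc2c(OC)cc(Oc3c(OC)cc(OCc4ccccc4)cc3OC)cc2OC)cc1OC | intermediate
13 | 3,5-dimethoxy-4-[2,6-dimethoxy-4-(3,4,5-trimethoxyphenoxy)phenoxy]phenol | COc1c(OC)cc(Oc2c(OC)cc(Oc3c(OC)cc(O)cc3OC)cc2OC)cc1OC | intermediate
14 | syringic acid (4-hydroxy-3,5-dimethoxybenzoic acid) | OC(=O)c1cc(OC)c(O)c(OC)c1 | starting material
15 | benzyl 4-(benzyloxy)-3,5-dimethoxybenzoate | O=C(OCc1ccccc1)c1cc(OC)c(OCc2ccccc2)c(OC)c1 | intermediate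
16 | benzyl 4-(benzyloxy)-2-bromo-3,5-dimethoxybenzoate | O=C(OCc1ccccc1)c1cc(OC)c(OCc2ccccc2)c(OC)c1Br | intermediate
17 | benzyl 4-(benzyloxy)-3,5-dimethoxy-2-{3,5-dimethoxy-4-[2,6-dimethoxy-4-(3,4,5-trimethoxyphenoxy)phenoxy]phenoxy}benzoate | O=C(OCc1ccccc1)c1cc(OC)c(OCc2ccccc2)c(OC)c1Oc1cc(OC)c(Oc2cc(OC)c(Oc3cc(OC)c(OC)c(OC)c3)c(OC)c2)c(OC)c1 | intermediate
18 | 4-hydroxy-3,5-dimethoxy-2-{3,5-dimethoxy-4-[2,6-dimethoxy-4-(3,4,5-trimethoxyphenoxy)phenoxy]phenoxy}benzoic acid | OC(=O)c1cc(OC)c(O)c(OC)c1Oc1cc(OC)c(Oc2cc(OC)c(Oc3cc(OC)c(OC)c(OC)c3)c(OC)c2)c(OC)c1 | intermediate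
19 | 3,5-dimethoxy-4-oxo-1-{4-[4-(4-(benzyloxy)-2,6-dimethoxyphenoxy)-2,6-dimethoxyphenoxy]-2,6-dimethoxyphenoxy}-2-{3,5-dimethoxy-4-[2,6-dimethoxy-4-(3,4,5-trimethoxyphenoxy)phenoxy]phenoxy}cyclohexa-2,5-diene-1-carboxylic acid (quinol ether acid) | OC(=O)C1(Oc2c(OC)cc(Oc3c(OC)cc(Oc4c(OC)cc(OCc5ccccc5)cc4OC)cc3OC)cc2OC)C=C(OC)C(=O)C(OC)=C1Oc1cc(OC)c(Oc2cc(OC)c(Oc3cc(OC)c(OC)c(OC)c3)c(OC)c2)c(OC)c1 | intermediate (not isolated)
20 | 4-{4-[4-(4-(benzyloxy)-2,6-dimethoxyphenoxy)-2,6-dimethoxyphenoxy]-2,6-dimethoxyphenoxy}-2,6-dimethoxy-3-{3,5-dimethoxy-4-[2,6-dimethoxy-4-(3,4,5-trimethoxyphenoxy)phenoxy]phenoxy}phenol (protected heptamer) | COc1cc(Oc2c(OC)cc(Oc3c(OC)cc(Oc4c(OC)cc(OCc5ccccc5)cc4OC)cc3OC)cc2OC)c(Oc2cc(OC)c(Oc3cc(OC)c(Oc4cc(OC)c(OC)c(OC)c4)c(OC)c3)c(OC)c2)c(OC)c1O | intermediate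
21 | CNP0304148.0, heptameric fuhalol-type phlorotannin with seventeen free OH (rings A–G as defined above) | Oc1cc(O)c(Oc2cc(O)c(Oc3cc(O)c(Oc4cc(O)c(O)c(O)c4Oc4cc(O)c(Oc5cc(O)c(Oc6cc(O)c(O)c(O)c6)c(O)c5)c(O)c4)c(O)c3)c(O)c2)c(O)c1 | target

**Step count and risks**

Total step count: 14. Longest linear sequence: 12 steps (steps 1–8, then 11–14); steps 9–10 form the short ring-D branch.

Steps most likely to fail:

1. Step 13 (Proposed new method). Three processes may go wrong: scrambling of chain lengths through reversible quinone-ketal formation and aryloxy redistribution between phenoxyl radicals, homocoupling of the hydroxy acid partner, and further oxidation of the product phenol. The fallback uses known SNAr/Dakin and Ullmann chemistry; it sets out from 5 (with 11 and 13) and comes back to the route at 20. Bromination of 5 with NBS in MeCN at one of its two equivalent free positions should give 3-bromo-4-fluoro-2,6-dimethoxybenzaldehyde F1. SNAr of the caesium phenoxide of 11 at the fluoride para to the formyl group (Cs2CO3, DMSO) should give the tetrameric bromo aldehyde F2. Cu-catalysed (CuI/picolinic acid/K3PO4) or Pd-catalysed etherification of the flanked bromide with phenol 13 should give the heptameric aldehyde F3. Dakin oxidation (mCPBA, then K2CO3/MeOH) through the heptamer formate F4 should then deliver 20.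

2. Step 11. Oxidative addition at the di-ortho-substituted bromide may be too slow, so that protodebromination or attack of the phenoxide on the benzyl ester takes over. The fallback switches to a carboxylate-assisted (Hurtley-type) condensation of an o-bromobenzoic acid; it sets out from 16 and comes back at 18. Saponification (LiOH, THF–H2O) should give 4-(benzyloxy)-2-bromo-3,5-dimethoxybenzoic acid F5. Its potassium salt is condensed with 13 (Cu/Cu2O, K2CO3, DMF, 120 °C), the ortho carboxylate delivering copper to the C–Br bond, to give the aryloxy acid F6. Hydrogenolysis (H2, Pd/C) of the remaining benzyl ether should give 18.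

3. Step 14. Dealkylation of sixteen ethers may stop short, and the air-sensitive polyphenol may oxidise during isolation. The fallback isolates the product through a stable derivative; it sets out from 20 and comes back at 21. The crude BBr3 product is peracetylated (Ac2O, pyridine) to the heptadecaacetate F7, which can be purified on silica and separated from species that still carry methyl ethers (these are resubjected to BBr3). Acid-catalysed methanolysis of F7 under argon (catalytic AcCl in degassed MeOH) should release 21 without exposure to base.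

**Further compounds**

F1 | step 13 | 3-bromo-4-fluoro-2,6-dimethoxybenzaldehyde | O=Cc1c(OC)cc(F)c(Br)c1OC
F2 | step 13 | 3-bromo-4-{4-[4-(4-(benzyloxy)-2,6-dimethoxyphenoxy)-2,6-dimethoxyphenoxy]-2,6-dimethoxyphenoxy}-2,6-dimethoxybenzaldehyde | O=Cc1c(OC)cc(Oc2c(OC)cc(Oc3c(OC)cc(Oc4c(OC)cc(OCc5ccccc5)cc4OC)cc3OC)cc2OC)c(Br)c1OC
F3 | step 13 | 4-{4-[4-(4-(benzyloxy)-2,6-dimethoxyphenoxy)-2,6-dimethoxyphenoxy]-2,6-dimethoxyphenoxy}-2,6-dimethoxy-3-{3,5-dimethoxy-4-[2,6-dimethoxy-4-(3,4,5-trimethoxyphenoxy)phenoxy]phenoxy}benzaldehyde | O=Cc1c(OC)cc(Oc2c(OC)cc(Oc3c(OC)cc(Oc4c(OC)cc(OCc5ccccc5)cc4OC)cc3OC)cc2OC)c(Oc2cc(OC)c(Oc3cc(OC)c(Oc4cc(OC)c(OC)c(OC)c4)c(OC)c3)c(OC)c2)c1OC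
F4 | step 13 | formate ester of 20 (aryl formate at ring-D C4) | O=COc1c(OC)cc(Oc2c(OC)cc(Oc3c(OC)cc(Oc4c(OC)cc(OCc5ccccc5)cc4OC)cc3OC)cc2OC)c(Oc2cc(OC)c(Oc3cc(OC)c(Oc4cc(OC)c(OC)c(OC)c4)c(OC)c3)c(OC)c2)c1OC
F5 | step 11 | 4-(benzyloxy)-2-bromo-3,5-dimethoxybenzoic acid | OC(=O)c1cc(OC)c(OCc2ccccc2)c(OC)c1Br
F6 | step 11 | 4-(benzyloxy)-3,5-dimethoxy-2-{3,5-dimethoxy-4-[2,6-dimethoxy-4-(3,4,5-trimethoxyphenoxy)phenoxy]phenoxy}benzoic acid | OC(=O)c1cc(OC)c(OCc2ccccc2)c(OC)c1Oc1cc(OC)c(Oc2cc(OC)c(Oc3cc(OC)c(OC)c(OC)c3)c(OC)c2)c(OC)c1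
F7 | step 14 | heptadecaacetate of the target (all seventeen OH acetylated) | CC(=O)Oc1cc(OC(C)=O)c(Oc2cc(OC(C)=O)c(Oc3cc(OC(C)=O)c(Oc4cc(OC(C)=O)c(OC(C)=O)c(OC(C)=O)c4Oc4cc(OC(C)=O)c(Oc5cc(OC(C)=O)c(Oc6cc(OC(C)=O)c(OC(C)=O)c(OC(C)=O)c6)c(OC(C)=O)c5)c(OC(C)=O)c4)c(OC(C)=O)c3)c(OC(C)=O)c2)c(OC(C)=O)c1
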